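## Retrosynthetic overview

- In chroman numbering (O1, C2 gem-dimethyl, C3 carbinol, C4 methylene, C5/C7 hydroxyls, C6 methyl, C8 acyl), the last bonds cut are the two methyl–O and one benzyl–O ether bonds and the C8–acyl bond (Friedel–Crafts). This leaves a 3-benzyloxy-5,7-dimethoxy-2,2,6-trimethylchroman.
- The dimethylpyran is cut at O1–C2 (cyclodehydration of a phenol tertiary carbinol) and at both C2–CH3 bonds (methyl Grignard on a dihydrocoumarin).
- The strategy rests on one feature: C4 is an unsubstituted benzylic CH2 ortho to O1, and C3 is the only stereocentre. O1–C8a–C4a–C4 is therefore a hidden ortho-quinone methide and C3–C2 a benzyloxy-enolate, so the lactone is cut at C4–C3 and O1–C2 into an ortho-(sulfonylmethyl)phenol and a benzyloxyacetyl unit on a chiral carbene.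
- The acid chloride is not offered to the phenoxide directly, because it would O-acylate it before sulfinate is lost. It is first turned into its N-acylimidazole, from which the carbene makes the enolate.
- Ring order: the benzene ring is bought; the lactone ring is formed in the key step, then opened and re-closed as the 2,2-dimethylpyran.

Key step: step 4

Remark: chroman numbering (O1, C2, C3, C4, C4a, C5–C8, C8a) is used for all bicyclic compounds.

Assumption: the facial sense of the aminoindanol-derived triazolium catalyst with an alkoxy enolate is taken from the usual model for azolium enolates and has not been derived rigorously here. The (5aR,10bS) salt is written below; its mirror image, equally available, is used with no other change if the first run shows the 3R lactone.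

## Route

Step 1
Reactants: 1 4-hydroxy-2,6-dimethoxybenzaldehyde
Product: 2 3,5-dimethoxy-4-methylphenol
Conditions: H2 (3 atm), 10% Pd/C, AcOH, conc. HCl (cat.), rt
Reagents that add atoms: none
Why: Catalytic hydrogenation of the aldehyde to the benzylic alcohol and acid-assisted benzylic hydrogenolysis of its C–O bond, which is activated by the para hydroxyl and both ortho methoxy groups; the aryl ethers and the ring should not be touched.

Step 2
Reactants: 2 3,5-dimethoxy-4-methylphenol
Product: 3 3,5-dimethoxy-4-methyl-2-[(phenylsulfonyl)methyl]phenol
Conditions: (CH2O)n (1.0 equiv), PhSO2Na (3 equiv), HCO2H–H2O (1:1), rt; 2 in 1.3-fold excess over formaldehyde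
Reagents that add atoms: formaldehyde (as paraformaldehyde), C=O; sodium benzenesulfinate, [Na+].[O-]S(=O)c1ccccc1
Why: Mannich-type three-component sulfonylmethylation, in which ortho-hydroxymethylation of the activated phenol, ionisation in formic acid to the benzylic cation and S-alkylation of the sulfinate follow one another; the two free ortho carbons of 2 are equivalent, so one mono-product should form, and limiting formaldehyde with excess sulfinate holds back a second substitution.

Step 3
Reactants: 4 benzyloxyacetyl chloride
Product: 5 2-(benzyloxy)-1-(1H-imidazol-1-yl)ethan-1-one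
Conditions: imidazole (2.1 equiv), CH2Cl2, 0 °C → rt; filter, concentrate, use fresh
Reagents that add atoms: imidazole, c1cnc[nH]1
Why: N-acylation of imidazole by the acid chloride, with the second equivalent taking up HCl; it gives an acyl donor that acylates a phenoxide only slowly but passes its acyl group readily to a carbene.

Step 4
Reactants: 3 3,5-dimethoxy-4-methyl-2-[(phenylsulfonyl)methyl]phenol; 5 2-(benzyloxy)-1-(1H-imidazol-1-yl)ethan-1-one
Product: 7 (3S)-3-(benzyloxy)-5,7-dimethoxy-6-methylchroman-2-one, via o-quinone methide 6 (not isolated)
Conditions: (5aR,10bS)-2-mesityl-5a,10b-dihydro-4H,6H-indeno[2,1-b][1,2,4]triazolo[4,3-d][1,4]oxazin-2-ium tetrafluoroborate (15 mol%), Cs2CO3 (2.5 equiv), 4 Å molecular sieves, THF, 0 °C → rt; 5 (1.5 equiv) added over 2 h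
Reagents that add atoms: none
Why: Proposed new method: Cs2CO3 deprotonates 3, whose phenoxide expels benzenesulfinate to give the ortho-quinone methide 6, stabilised by the methoxy groups ortho and para to the methide carbon, while the carbene freed from the triazolium salt is acylated by 5 and deprotonated to the benzyloxy-substituted azolium enolate; the enolate α-carbon adds to the unsubstituted methide carbon (C4–C3 bond) and the phenoxide so formed acylates on the acyl azolium (O1–C2 bond) and releases the carbene. The closest known reaction type is the carbene-catalysed formal [4+2] annulation of azolium enolates from N-acylimidazoles with ortho-quinone methides that are made in the flask and carry no substituent on the methide carbon, which gives 3-substituted dihydrocoumarins; new here are the alkoxy group on the enolate and the release of the methide from a sulfone by carbonate beside the acyl donor. The lactone ring closes by 6-exo-trig attack of the phenoxide on the acyl azolium after the intermolecular conjugate addition. C3, the only stereocentre, is set by the catalyst: its aminoindanol backbone shields one face of the enolate, so that C4 bonds to the Si face of the α-carbon (O-benzyl > enolate carbon > H), which is 3S. The step needs chemoselectivity for C–C bond formation through 6 over O-acylation of the phenoxide of 3, and this rests on the low acylating power of the imidazolide toward phenoxide, its slow addition and the fast loss of sulfinate from the electron-rich ring; there is no regiochemical question, since 3 has one sulfonylmethyl group and gives one methide. The weak heterogeneous base and the low temperature are meant to leave the α-proton of the lactone, less acidic than that of the 3-aryl lactones of the known reaction, untouched.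

Step 5
Reactants: 7 (3S)-3-(benzyloxy)-5,7-dimethoxy-6-methylchroman-2-one
Product: 9 2-[(2S)-2-(benzyloxy)-3-hydroxy-3-methylbutyl]-3,5-dimethoxy-4-methylphenol, via methyl ketone 8 (not isolated)
Conditions: MeMgBr (4 equiv), THF, −78 → 0 °C; aq. NH4Cl
Reagents that add atoms: methylmagnesium bromide, C[Mg]Br
Why: Double Grignard addition to the aryl ester, in which the first equivalent opens the lactone to ketone 8 with phenoxide as leaving group and the second adds to the chelated α-benzyloxy ketone faster than it enolises it, so C3 should keep its configuration (pre-mixing the reagent with anhydrous CeCl3 is held in reserve should any erosion be seen).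

Step 6
Reactants: 9 2-[(2S)-2-(benzyloxy)-3-hydroxy-3-methylbutyl]-3,5-dimethoxy-4-methylphenol
Product: 10 (3S)-3-(benzyloxy)-5,7-dimethoxy-2,2,6-trimethyl-3,4-dihydro-2H-chromene
Conditions: p-TsOH·H2O (20 mol%), toluene, 80 °C
Reagents that add atoms: none
Why: Acid-catalysed cyclodehydration, in which the tertiary alcohol ionises and the phenol oxygen captures the cation in a six-membered closure (O1–C2 bond), the known way from 2-(2-oxy-3-hydroxy-3-methylbutyl)phenols to 2,2-dimethylchroman-3-ols; no bond to C3 is broken, so it stays S.

Step 7
Reactants: 10 (3S)-3-(benzyloxy)-5,7-dimethoxy-2,2,6-trimethyl-3,4-dihydro-2H-chromene; 11 3-phenylpropanoyl chloride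
Product: 12 1-[(3S)-3-(benzyloxy)-5,7-dimethoxy-2,2,6-trimethyl-3,4-dihydro-2H-chromen-8-yl]-3-phenylpropan-1-one
Conditions: 11 (1.3 equiv), SnCl4 (1.3 equiv), CH2Cl2, −40 → 0 °C
Reagents that add atoms: none
Why: Friedel–Crafts acylation at C8, the only aromatic C–H, which is ortho to O1 and to the 7-methoxy group and para to the 5-methoxy group; the mild Lewis acid and low temperature should spare the benzyl ether and the tertiary aryl ether and keep the acid chloride from closing to indan-1-one.

Step 8
Reactants: 12 1-[(3S)-3-(benzyloxy)-5,7-dimethoxy-2,2,6-trimethyl-3,4-dihydro-2H-chromen-8-yl]-3-phenylpropan-1-one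
Product: 13 1-[(3S)-3,5,7-trihydroxy-2,2,6-trimethyl-3,4-dihydro-2H-chromen-8-yl]-3-phenylpropan-1-one
Conditions: BBr3 (6 equiv), CH2Cl2, −78 → 0 °C; then MeOH, H2O
Reagents that add atoms: none
Why: Lewis-acid ether cleavage, in which BBr3 complexes each ether oxygen and bromide attacks the methyl or benzyl carbon, freeing both phenols and the C3 alcohol; the O1–C2 bond offers no carbon open to SN2 and its ionisation is disfavoured by the oxygen on C3, and the C3–O bond is not broken, so 3S is kept.

## Compound list

1 | 4-hydroxy-2,6-dimethoxybenzaldehyde | COc1cc(O)cc(OC)c1C=O | starting material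
2 | 3,5-dimethoxy-4-methylphenol | COc1cc(O)cc(OC)c1C | intermediate
3 | 3,5-dimethoxy-4-methyl-2-[(phenylsulfonyl)methyl]phenol | Cc1c(OC)c(CS(=O)(=O)c2ccccc2)c(O)cc1OC | intermediate
4 | benzyloxyacetyl chloride | O=C(Cl)COCc1ccccc1 | starting material
5 | 2-(benzyloxy)-1-(1H-imidazol-1-yl)ethan-1-one | O=C(COCc1ccccc1)n1ccnc1 | intermediate
6 | 3,5-dimethoxy-4-methyl-6-methylidenecyclohexa-2,4-dien-1-one (ortho-quinone methide, not isolated) | C=C1C(=O)C=C(OC)C(C)=C1OC | intermediate
7 | (3S)-3-(benzyloxy)-5,7-dimethoxy-6-methylchroman-2-one | Cc1c(OC)c2c(cc1OC)OC(=O)[C@@H](OCc1ccccc1)C2 | intermediate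
8 | (3S)-3-(benzyloxy)-4-(6-hydroxy-2,4-dimethoxy-3-methylphenyl)butan-2-one (not isolated) | CC(=O)[C@@H](OCc1ccccc1)Cc1c(O)cc(OC)c(C)c1OC | intermediate
9 | 2-[(2S)-2-(benzyloxy)-3-hydroxy-3-methylbutyl]-3,5-dimethoxy-4-methylphenol | CC(C)(O)[C@@H](OCc1ccccc1)Cc1c(O)cc(OC)c(C)c1OC | intermediate
10 | (3S)-3-(benzyloxy)-5,7-dimethoxy-2,2,6-trimethyl-3,4-dihydro-2H-chromene | Cc1c(OC)c2c(cc1OC)OC(C)(C)[C@@H](OCc1ccccc1)C2 | intermediate
11 | 3-phenylpropanoyl chloride | O=C(Cl)CCc1ccccc1 | starting material
12 | 1-[(3S)-3-(benzyloxy)-5,7-dimethoxy-2,2,6-trimethyl-3,4-dihydro-2H-chromen-8-yl]-3-phenylpropan-1-one | Cc1c(OC)c2c(c(C(=O)CCc3ccccc3)c1OC)OC(C)(C)[C@@H](OCc1ccccc1)C2 | intermediate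
13 | 1-[(3S)-3,5,7-trihydroxy-2,2,6-trimethyl-3,4-dihydro-2H-chromen-8-yl]-3-phenylpropan-1-one | Cc1c(O)c2c(c(C(=O)CCc3ccccc3)c1O)OC(C)(C)[C@@H](O)C2 | target

## Step count and risks

Total step count: 8. Longest linear sequence: 7 (steps 1, 2, 4, 5, 6, 7, 8); step 3 is a one-step branch.

Steps most likely to fail:

**Step 4 (Proposed new method).** Several processes could defeat it:
- O-acylation of the phenoxide of 3 by 5 or by the acyl azolium before sulfinate is lost;
- self-condensation of the methide through C-attack by the phenoxide;
- alkylation of the carbene by the methide;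
- weak facial control with the alkoxy enolate;
- epimerisation of the lactone α-carbon under the base.

The fallback uses known chemistry, sets out from 2 and comes back at 10. Phenol 2 is condensed with 3-methylbut-2-enal (phenylboronic acid, AcOH, toluene, reflux) to give 5,7-dimethoxy-2,2,6-trimethyl-2H-chromene F1. Jacobsen–Katsuki epoxidation follows, with (S,S)-N,N'-bis(3,5-di-tert-butylsalicylidene)-1,2-cyclohexanediamine manganese chloride (a trivalent manganese complex), NaOCl and 4-phenylpyridine N-oxide in CH2Cl2 at 0 °C. By the established sense for 2,2-dimethylchromenes this should give (3S,4S)-3,4-epoxy-5,7-dimethoxy-2,2,6-trimethylchromane F2, which is used crude. Hydride opening at the benzylic C4 (LiAlH4, THF, 0 °C) should give (3S)-5,7-dimethoxy-2,2,6-trimethylchroman-3-ol F3. Benzylation (NaH, BnBr, Bu4NI, DMF) then gives 10.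

**Step 2.** The product still has a nucleophilic ortho carbon and a benzylic sulfone that can re-ionise in acid. A second sulfonylmethylation or methylene bridging between two rings may therefore erode the yield. The fallback sets out from 2 and comes back at 3. Magnesium-mediated ortho-formylation (MgCl2, Et3N, paraformaldehyde, MeCN, reflux) stops after one formyl group, which deactivates the ring, and gives 6-hydroxy-2,4-dimethoxy-3-methylbenzaldehyde F4. NaBH4 in MeOH at 0 °C gives 2-(hydroxymethyl)-3,5-dimethoxy-4-methylphenol F5, which is used at once. Treatment with PhSO2Na in HCO2H–H2O at rt exchanges the benzylic hydroxyl for the sulfonyl group and gives 3, with no free formaldehyde present.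

**Step 8.** Lewis-acid ionisation of the tertiary O1–C2 bond is possible, helped by chelation of boron between the C8 carbonyl and O1. It would open the pyran, allow re-closure onto the C5 oxygen or contraction to a dihydrobenzofuran, or lead to bromide exchange at C3. The fallback avoids Lewis acid altogether, sets out from 12 and comes back at 13. Hydrogenolysis (H2, 10% Pd/C, EtOAc, rt) removes the benzyl group to give 1-[(3S)-3-hydroxy-5,7-dimethoxy-2,2,6-trimethyl-3,4-dihydro-2H-chromen-8-yl]-3-phenylpropan-1-one F6. Both methyl ethers, ortho and para to the ketone, are then cleaved by nucleophilic demethylation with NaSEt (excess) in DMF at 130 °C, followed by acidification, to give 13. The second demethylation, on a ring that already carries a phenoxide, is expected to need the forcing end of these conditions.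

Further compounds
F1 | step 4 | 5,7-dimethoxy-2,2,6-trimethyl-2H-chromene | Cc1c(OC)c2c(cc1OC)OC(C)(C)C=C2
F2 | step 4 | (3S,4S)-3,4-epoxy-5,7-dimethoxy-2,2,6-trimethylchromane | Cc1c(OC)c2c(cc1OC)OC(C)(C)[C@H]1O[C@H]12
F3 | step 4 | (3S)-5,7-dimethoxy-2,2,6-trimethylchroman-3-ol | Cc1c(OC)c2c(cc1OC)OC(C)(C)[C@@H](O)C2
F4 | step 2 | 6-hydroxy-2,4-dimethoxy-3-methylbenzaldehyde | Cc1c(OC)cc(O)c(C=O)c1OC
F5 | step 2 | 2-(hydroxymethyl)-3,5-dimethoxy-4-methylphenol | Cc1c(OC)cc(O)c(CO)c1OC
F6 | step 8 | 1-[(3S)-3-hydroxy-5,7-dimethoxy-2,2,6-trimethyl-3,4-dihydro-2H-chromen-8-yl]-3-phenylpropan-1-one | Cc1c(OC)c2c(c(C(=O)CCc3ccccc3)c1OC)OC(C)(C)[C@@H](O)C2
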